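Late in the south-west run, which is this very flask followed so far, product still climbs: 74.5 % at 6.00 min, 81.4 % at 10.0 min. Where can it stop?

- south-west: substrate 0.050 M; reagent 0.045 M; the very flask that is asked about, followed so far
- flask: substrate 0.050 M; reagent 0.0450 M; time 12 min

- south-west (time / min: product / %, substrate / %): 0.500: 11.5, 87.9; 1.33: 33.1, 66.9; 2.50: 49.6, 49.6; 4.00: 67.8, 34.1; 6.00: 74.5, 20.9; 8.00: 78.4, 15.3; 10.0: 81.4, 15.7

(readings scatter by 1 percentage point)

- removed product is counted in
- additions bring no volume worth counting

- elm: at 12 min add reagent, 100 % of the amount charged, then wait 4.0 min
- birch: at 12 min take out 90 % of the product then present, then wait 4.0 min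
- larch: change nothing and wait 4.0 min more
- cedar: at 12 min add substrate, 50.0 % of the amount charged, then wait 4.0 min

- product, in percent of the substrate first charged, at 12 min
- the remedy with the largest gain of product, or "none" below 2 percentage points (elm / birch / larch / cedar / none)
- product present, with what was taken out counted in, in percent of the substrate first charged, after elm
- product present, with what was taken out counted in, in percent of the substrate first charged, after birch

Reagent is charged below substrate. With one reagent per product, reagent is therefore the limiting reagent, and the reagent charge over the substrate charge, 90.0 %, is the reagent ceiling: the product, in percent of the substrate charged, that the reagent can pay for.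

My own reckoning joins the two ends of the run. The early end treats product as closing its gap to the ceiling at a steady rate, and the first reading gives 0.273 min⁻¹, so 86.6 % at 12 min. That link is weak: the same rate gives 84.2 % at 10.0 min, more than was read, and the miss of 2.8 percentage points stands against a scatter of 1 point. So it is reforged from the late end. The gap is 15 points at 6.00 min and 8.6 points at 10.0 min, which gives a slower 0.147 min⁻¹. Carried forward, that rate gives 83.6 % at 12 min. Elm doubles the reagent and lifts the ceiling to 100 %; the other remedies add no reagent and leave it where it was.

The forecast says 83 %, under my figure, and names elm, with 92 % after elm and 88 % after birch, holding that “extra reagent should consume most of the remaining substrate”.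

The flask gives 82.4 %; elm gains 13 points and reaches 95.8 %, while birch reaches 84.7 %, a gain of 2.3 points.

    substrate ⇌ reactive form (K = 0.440, k = 0.00470 s⁻¹)
    reagent + reactive form → product (k = 54.0 M⁻¹ s⁻¹)
    reagent ⇌ dormant form (K = 1.30, k = 0.00200 s⁻¹)

Up to 6.00 min in the flask, free reagent fell to 0.385 % of its charge, with 0.00652 M standing as dormant form. Dormant form then fell to 0.00378 M at 12.0 min, when product, dormant form and free reagent together make 90.0 % against the ceiling of 90.0 %, and product in the flask stands at 90.0 % at 120 min. A neighbour charged with 0.018 M of reagent has a ceiling of 36.0 %, and its product at 12.0 min is 34.9 %.

Readings and results were computed for substances that don't exist; noise was put on by code.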